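**Strategy**

The cyclohexanone ring (C1 carbonyl, C2 methine, quaternary C3, C4 methine, C5, C6) is not closed as a six-membered ring. C2 begins as an exocyclic (R)-configured mesyloxy carbon on the carbinol carbon of a 2-allyl-2,3-dimethylcyclopentanol. With Et3Al the quaternary ring carbon shifts onto that carbon. One operation should therefore enlarge the ring, create the C1 ketone and set the epimerisable C2 methyl stereocentre (probably the less stable epimer) by inversion, with retention at the migrating carbon. The step exploits the C1(=O)–C2(H)(CH3)–C3(quaternary) array. The allyl group then becomes the aldehyde for a Nozaki–Hiyama–Kishi union with the aryl vinyl iodide; resorcinol oxidation gives the hydroxyquinone last.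

Key step: step 6

Remark on the chemistry: compounds 5–9 are written as the C1 epimer expected from step 3. The other C1 epimer, if formed, converges on 10, because C1 becomes the carbonyl carbon in step 6.

**Route**

Step 1
Reactants: 1 2-bromocyclopent-2-en-1-one
Product: 2 2-(prop-2-en-1-yl)cyclopent-2-en-1-one
Conditions: allylSnBu3 (1.2 equiv), Pd(PPh3)4 (5 mol%), CuI (10 mol%), DMF, 60 °C
Reagents that add atoms: allyltributylstannane, C=CC[Sn](CCCC)(CCCC)CCCC
Why: Stille coupling at the sp2 C–Br bond of the α-bromo enone with allyl transfer from tin should give the 2-allyl enone; no stereocentre is formed.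

Step 2
Reactants: 2 2-(prop-2-en-1-yl)cyclopent-2-en-1-one
Product: 4 (2S,3S)-2,3-dimethyl-2-(prop-2-en-1-yl)cyclopentan-1-one, via bromomagnesium enolate 3 (not isolated)
Conditions: MeMgBr (1.2 equiv), CuBr·SMe2 (5 mol%), 1-[2-(dicyclohexylphosphino)ferrocenyl]ethyldiphenylphosphine (6 mol%, the enantiomer that gives the 3S centre), t-BuOMe, −78 °C; then MeI (5 equiv), DMPU, −78 → 0 °C
Reagents that add atoms: methylmagnesium bromide, C[Mg]Br; iodomethane, CI
Why: Copper-catalysed asymmetric conjugate addition sets C3 (S) by ligand control, and the regiodefined magnesium enolate 3 is methylated anti to the new C3 methyl, so the quaternary C2 forms with methyl trans and allyl cis to the C3 methyl (conjugate addition–enolate alkylation).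

Step 3
Reactants: 4 (2S,3S)-2,3-dimethyl-2-(prop-2-en-1-yl)cyclopentan-1-one
Product: 6 1-[(1R,2S,3S)-1-hydroxy-2,3-dimethyl-2-(prop-2-en-1-yl)cyclopentyl]ethan-1-one, via enol ether carbinol 5 (not isolated)
Conditions: CH2=C(OEt)Li (from ethyl vinyl ether, t-BuLi, THF, −78 → 0 °C), THF, −78 °C; then 1 M HCl, THF, 0 °C
Reagents that add atoms: 1-ethoxyvinyllithium (from ethyl vinyl ether and t-BuLi), [Li]C(=C)OCC; water, O
Why: 1,2-Addition of the acyl anion equivalent, expected mainly anti to the allyl group, followed by acid hydrolysis of the enol ether should give the tertiary α-hydroxy methyl ketone; the C1 configuration is inconsequential because C1 later becomes the carbonyl carbon.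

Step 4
Reactants: 6 1-[(1R,2S,3S)-1-hydroxy-2,3-dimethyl-2-(prop-2-en-1-yl)cyclopentyl]ethan-1-one
Product: 7 (1R,2S,3S)-1-[(1R)-1-hydroxyethyl]-2,3-dimethyl-2-(prop-2-en-1-yl)cyclopentan-1-ol
Conditions: (S)-Me-CBS oxazaborolidine (20 mol%), catecholborane (2.5 equiv), toluene, −78 °C; then MeOH, aq. NaOH
Reagents that add atoms: none
Why: CBS reduction with catecholborane, which should leave the terminal alkene alone, delivers hydride under catalyst control with the tertiary carbinol carbon as the large group, setting the (R)-carbinol that becomes C2 of the cyclohexanone.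

Step 5
Reactants: 7 (1R,2S,3S)-1-[(1R)-1-hydroxyethyl]-2,3-dimethyl-2-(prop-2-en-1-yl)cyclopentan-1-ol
Product: 8 (1R)-1-[(1R,2S,3S)-1-hydroxy-2,3-dimethyl-2-(prop-2-en-1-yl)cyclopentyl]ethyl methanesulfonate
Conditions: MsCl (1.1 equiv), Et3N (2 equiv), CH2Cl2, −20 °C
Reagents that add atoms: methanesulfonyl chloride, CS(=O)(=O)Cl
Why: Sulfonylation should select the secondary hydroxyl, because the tertiary one is too hindered, and proceeds with retention at the carbinol carbon.

Step 6
Reactants: 8 (1R)-1-[(1R,2S,3S)-1-hydroxy-2,3-dimethyl-2-(prop-2-en-1-yl)cyclopentyl]ethyl methanesulfonate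
Product: 10 (2R,3S,4S)-2,3,4-trimethyl-3-(prop-2-en-1-yl)cyclohexan-1-one, via diethylaluminium alkoxide 9 (not isolated)
Conditions: Et3Al (3 equiv), CH2Cl2, −78 °C
Reagents that add atoms: none
Why: Et3Al converts the tertiary hydroxyl into alkoxide 9 and assists ionisation of the secondary mesylate; the ring bond from the carbinol carbon to the quaternary carbon, anti-periplanar to the C–OMs bond, shifts to the exocyclic carbon while the alkoxide oxygen becomes the carbonyl, so the cyclopentane grows by one carbon into the cyclohexanone. The closest known reaction type is the organoaluminium-promoted semipinacol (pinacol-type) 1,2-shift of 2-sulfonyloxy carbinols, used here as a ring expansion. No ring is closed by cyclisation: the six-membered ring arises by a suprafacial 1,2-alkyl shift that inserts the exocyclic carbon between the carbonyl carbon and the quaternary carbon. The new stereocentre (C2 of 10) is controlled by the (R)-mesylate carbon, which is inverted by backside entry of the migrating carbon, while the quaternary carbon migrates with retention and C4 is untouched. The step needs migration of the quaternary carbon in preference to the C5 methylene and no loss of the kinetically set C2 configuration; the higher migratory aptitude of the fully substituted carbon and the aprotic conditions at −78 °C should secure both.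

Step 7
Reactants: 10 (2R,3S,4S)-2,3,4-trimethyl-3-(prop-2-en-1-yl)cyclohexan-1-one
Product: 12 2-[(1S,2R,6S)-1,2,6-trimethyl-3-oxocyclohexyl]acetaldehyde, via secondary ozonide 11 (not isolated)
Conditions: O3, CH2Cl2, −78 °C; then PPh3, −78 °C → rt
Reagents that add atoms: ozone, [O-][O+]=O
Why: Ozonolysis of the terminal alkene with reductive work-up should cleave the allyl group to the acetaldehyde side chain under neutral conditions that do not epimerise C2; the aldehyde is used crude.

Step 8
Reactants: 13 5-methylbenzene-1,3-diol (orcinol)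
Product: 14 4-chloro-5-methylbenzene-1,3-diol
Conditions: SO2Cl2 (1.0 equiv), Et2O, 0 °C
Reagents that add atoms: sulfuryl chloride, O=S(=O)(Cl)Cl
Why: Electrophilic aromatic chlorination with one equivalent should occur mainly at C4, para to one hydroxyl and ortho to the other, and not at the hindered C2 between the hydroxyls.

Step 9
Reactants: 14 4-chloro-5-methylbenzene-1,3-diol
Product: 15 2-chloro-1,5-bis(methoxymethoxy)-3-methylbenzene
Conditions: MOMCl (2.5 equiv), i-Pr2NEt (3 equiv), CH2Cl2, 0 °C → rt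
Reagents that add atoms: chloromethyl methyl ether, COCCl
Why: O-Alkylation of both phenols protects the resorcinol and provides the two ortho-directing groups needed for the next step.

Step 10
Reactants: 15 2-chloro-1,5-bis(methoxymethoxy)-3-methylbenzene
Product: 17 2-(but-2-yn-1-yl)-4-chloro-1,3-bis(methoxymethoxy)-5-methylbenzene, via aryllithium 16 (not isolated)
Conditions: n-BuLi (1.1 equiv), THF, 0 °C; then CuBr·SMe2 (10 mol%), 1-bromobut-2-yne (1.3 equiv), −78 °C → rt
Reagents that add atoms: 1-bromobut-2-yne, CC#CCBr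
Why: Directed ortho-metalation removes the only proton flanked by two methoxymethoxy groups, and copper-catalysed alkylation of 16 should favour SN2 attack at CH2 because the distal alkyne carbon carries a methyl group and the nucleophile is doubly ortho-substituted.

Step 11
Reactants: 17 2-(but-2-yn-1-yl)-4-chloro-1,3-bis(methoxymethoxy)-5-methylbenzene
Product: 19 4-chloro-2-[(2E)-3-iodobut-2-en-1-yl]-1,3-bis(methoxymethoxy)-5-methylbenzene, via alkenylzirconocene chloride 18 (not isolated)
Conditions: Cp2Zr(H)Cl (1.5 equiv), THF, rt → 40 °C; then I2, 0 °C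
Reagents that add atoms: iodine, [I][I]
Why: syn-Hydrozirconation of the internal alkyne, equilibrated by the slight excess of Cp2Zr(H)Cl, should place zirconium on the less hindered methyl-bearing carbon, and iodinolysis with retention gives the (E)-trisubstituted vinyl iodide.

Step 12
Reactants: 12 2-[(1S,2R,6S)-1,2,6-trimethyl-3-oxocyclohexyl]acetaldehyde; 19 4-chloro-2-[(2E)-3-iodobut-2-en-1-yl]-1,3-bis(methoxymethoxy)-5-methylbenzene
Product: 20 (2R,3S,4S)-3-[(2S,3E)-5-[3-chloro-2,6-bis(methoxymethoxy)-4-methylphenyl]-2-hydroxy-3-methylpent-3-en-1-yl]-2,3,4-trimethylcyclohexan-1-one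
Conditions: CrCl2 (4 equiv), N-[2-(4-isopropyl-4,5-dihydro-1,3-oxazol-2-yl)-6-methylphenyl]methanesulfonamide (4.4 equiv, the enantiomer matched to the S carbinol), Et3N (4.4 equiv), NiCl2 (2 mol%), THF, rt
Reagents that add atoms: none
Why: Nozaki–Hiyama–Kishi coupling: nickel-catalysed activation of the vinyl iodide and transfer to chromium gives an alkenyl nucleophile that should add to the aldehyde and not the ketone with retention of the E geometry, and the new carbinol centre (S) is set by the chiral sulfonamide ligand on chromium because the ring stereocentres are too remote to direct it.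

Step 13
Reactants: 20 (2R,3S,4S)-3-[(2S,3E)-5-[3-chloro-2,6-bis(methoxymethoxy)-4-methylphenyl]-2-hydroxy-3-methylpent-3-en-1-yl]-2,3,4-trimethylcyclohexan-1-one
Product: 21 (2R,3S,4S)-3-[(2S,3E)-5-(3-chloro-2,6-dihydroxy-4-methylphenyl)-2-hydroxy-3-methylpent-3-en-1-yl]-2,3,4-trimethylcyclohexan-1-one
Conditions: ZnBr2 (2 equiv), n-PrSH (4 equiv), CH2Cl2, 0 °C, 10 min
Reagents that add atoms: none
Why: Lewis acid-assisted thiolysis of the two aryl methoxymethyl ethers (acetal exchange) should be complete within minutes at 0 °C, conditions under which the allylic alcohol, the trisubstituted alkene and the C2 stereocentre are expected to survive.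

Step 14
Reactants: 21 (2R,3S,4S)-3-[(2S,3E)-5-(3-chloro-2,6-dihydroxy-4-methylphenyl)-2-hydroxy-3-methylpent-3-en-1-yl]-2,3,4-trimethylcyclohexan-1-one
Product: 22 2-chloro-5-hydroxy-3-methyl-6-[(2E,4S)-4-hydroxy-3-methyl-5-[(1S,2R,6S)-1,2,6-trimethyl-3-oxocyclohexyl]pent-2-en-1-yl]cyclohexa-2,5-diene-1,4-dione
Conditions: ON(SO3K)2 (2.5 equiv), KH2PO4 buffer (pH 6), acetone/H2O, 0 °C → rt
Reagents that add atoms: potassium nitrosodisulfonate, [K+].[K+].[O-]S(=O)(=O)N([O])S(=O)(=O)[O-]
Why: Teuber-type oxidation: the nitrosodisulfonate radical should oxidise the resorcinol at its only unsubstituted ring carbon, para to one hydroxyl, to the para-quinone while the other hydroxyl remains as the quinone hydroxyl, under buffered conditions that leave the alcohol, alkene and ketone untouched.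

**Compound list**

1 | 2-bromocyclopent-2-en-1-one | O=C1CCC=C1Br | starting material
2 | 2-(prop-2-en-1-yl)cyclopent-2-en-1-one | C=CCC1=CCCC1=O | intermediate
3 | bromomagnesium (3S)-3-methyl-2-(prop-2-en-1-yl)cyclopent-1-en-1-olate | C=CCC1=C(O[Mg]Br)CC[C@@H]1C | intermediate
4 | (2S,3S)-2,3-dimethyl-2-(prop-2-en-1-yl)cyclopentan-1-one | C=CC[C@@]1(C)[C@@H](C)CCC1=O | intermediate
5 | (1R,2S,3S)-1-(1-ethoxyethenyl)-2,3-dimethyl-2-(prop-2-en-1-yl)cyclopentan-1-ol | C=CC[C@@]1(C)[C@@H](C)CC[C@]1(O)C(=C)OCC | intermediate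
6 | 1-[(1R,2S,3S)-1-hydroxy-2,3-dimethyl-2-(prop-2-en-1-yl)cyclopentyl]ethan-1-one | C=CC[C@@]1(C)[C@@H](C)CC[C@]1(O)C(C)=O | intermediate
7 | (1R,2S,3S)-1-[(1R)-1-hydroxyethyl]-2,3-dimethyl-2-(prop-2-en-1-yl)cyclopentan-1-ol | C=CC[C@@]1(C)[C@@H](C)CC[C@]1(O)[C@@H](C)O | intermediate
8 | (1R)-1-[(1R,2S,3S)-1-hydroxy-2,3-dimethyl-2-(prop-2-en-1-yl)cyclopentyl]ethyl methanesulfonate | C=CC[C@@]1(C)[C@@H](C)CC[C@]1(O)[C@@H](C)OS(C)(=O)=O | intermediate
9 | diethylaluminium alkoxide of 8 | C=CC[C@@]1(C)[C@@H](C)CC[C@]1(O[Al](CC)CC)[C@@H](C)OS(C)(=O)=O | intermediate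
10 | (2R,3S,4S)-2,3,4-trimethyl-3-(prop-2-en-1-yl)cyclohexan-1-one | C=CC[C@@]1(C)[C@@H](C)CCC(=O)[C@@H]1C | intermediate
11 | (2R,3S,4S)-2,3,4-trimethyl-3-(1,2,4-trioxolan-3-ylmethyl)cyclohexan-1-one | O1COOC1C[C@@]2(C)[C@@H](C)CCC(=O)[C@@H]2C | intermediate
12 | 2-[(1S,2R,6S)-1,2,6-trimethyl-3-oxocyclohexyl]acetaldehyde | O=CC[C@@]1(C)[C@@H](C)CCC(=O)[C@@H]1C | intermediate
13 | 5-methylbenzene-1,3-diol (orcinol) | Cc1cc(O)cc(O)c1 | starting material
14 | 4-chloro-5-methylbenzene-1,3-diol | Cc1cc(O)cc(O)c1Cl | intermediate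
15 | 2-chloro-1,5-bis(methoxymethoxy)-3-methylbenzene | Cc1cc(OCOC)cc(OCOC)c1Cl | intermediate
16 | [3-chloro-2,6-bis(methoxymethoxy)-4-methylphenyl]lithium | Cc1cc(OCOC)c([Li])c(OCOC)c1Cl | intermediate
17 | 2-(but-2-yn-1-yl)-4-chloro-1,3-bis(methoxymethoxy)-5-methylbenzene | CC#CCc1c(OCOC)cc(C)c(Cl)c1OCOC | intermediate
18 | chlorobis(cyclopentadienyl)[(2E)-4-[3-chloro-2,6-bis(methoxymethoxy)-4-methylphenyl]but-2-en-2-yl]zirconium | Cc1cc(OCOC)c(C/C=C(\C)[Zr](Cl)(C2C=CC=C2)C3C=CC=C3)c(OCOC)c1Cl | intermediate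
19 | 4-chloro-2-[(2E)-3-iodobut-2-en-1-yl]-1,3-bis(methoxymethoxy)-5-methylbenzene | Cc1cc(OCOC)c(C/C=C(\C)I)c(OCOC)c1Cl | intermediate
20 | (2R,3S,4S)-3-[(2S,3E)-5-[3-chloro-2,6-bis(methoxymethoxy)-4-methylphenyl]-2-hydroxy-3-methylpent-3-en-1-yl]-2,3,4-trimethylcyclohexan-1-one | Cc1cc(OCOC)c(C/C=C(\C)[C@@H](O)C[C@@]2(C)[C@@H](C)CCC(=O)[C@@H]2C)c(OCOC)c1Cl | intermediate
21 | (2R,3S,4S)-3-[(2S,3E)-5-(3-chloro-2,6-dihydroxy-4-methylphenyl)-2-hydroxy-3-methylpent-3-en-1-yl]-2,3,4-trimethylcyclohexan-1-one | Cc1cc(O)c(C/C=C(\C)[C@@H](O)C[C@@]2(C)[C@@H](C)CCC(=O)[C@@H]2C)c(O)c1Cl | intermediate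
22 | 2-chloro-5-hydroxy-3-methyl-6-[(2E,4S)-4-hydroxy-3-methyl-5-[(1S,2R,6S)-1,2,6-trimethyl-3-oxocyclohexyl]pent-2-en-1-yl]cyclohexa-2,5-diene-1,4-dione | CC1=C(Cl)C(=O)C(C/C=C(\C)[C@@H](O)C[C@@]2(C)[C@@H](C)CCC(=O)[C@@H]2C)=C(O)C1=O | target

**Step count and risks**

Total step count: 14. Longest linear sequence: 10 steps (steps 1–7 and 12–14); the aryl branch (steps 8–11) joins at step 12.

Steps most likely to fail:

1. Step 6. The C5 methylene may shift in place of the quaternary carbon, or the alkoxide may close onto the mesylate carbon to an epoxide. The fallback sets out from 4 and returns at 10 by a carbenoid ring enlargement in which the more substituted α-carbon is the one expected to migrate. Ketone 4 is treated with 1,1-dibromoethyllithium (CH3CHBr2, LiN(i-Pr)2, THF, −95 °C) to give the dibromo carbinol F1 as its lithium alkoxide. Bromine–lithium exchange with n-BuLi (−95 → 0 °C) triggers α-elimination with 1,2-shift to the regiodefined lithium enolate F2, which is trapped with Me3SiCl as the silyl enol ether F3. C2 is then set by protonation of F3 at −78 °C with the chiral Brønsted acid SnCl4·(R)-2-hydroxy-2′-methoxy-1,1′-binaphthyl (enantiomer chosen for the 2R epimer), which should give 10. Stereocontrol at C2 is weaker here than in the main route, since substrate bias may oppose the reagent.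

2. Step 2. Methyl transfer to the α-substituted enone may be slow or poorly face-selective. The fallback sets out from 2 and returns at 7 by resolution through diastereomers. Me2CuLi (Et2O, −78 °C) followed by MeI/HMPA gives the trans ketone as the racemate, that is 4 with its enantiomer F4. Step 3 on this mixture gives 6 and, through the enol ether carbinol F5, its enantiomer F6. The oxazaborolidine reduction of step 4 fixes the new carbinol carbon as R in both series, so 7 is formed beside the diastereomer F7, from which it is separated by chromatography.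

3. Step 12. Reagent control at the new carbinol carbon may be weak, because the ring stereocentres are remote and the iodide is trisubstituted. The fallback sets out from 12 and 19 and returns at 20. Ligand-free coupling (CrCl2, NiCl2 cat., DMSO, rt) gives 20 together with its carbinol epimer F8. After separation, F8 is inverted under Mitsunobu conditions (4-nitrobenzoic acid, PPh3, DIAD, THF, 0 °C) to the (S)-4-nitrobenzoate F9, and brief methanolysis (K2CO3, MeOH, 0 °C) releases 20.

**Further compounds**

F1 | step 6 | (1R,2S,3S)-1-(1,1-dibromoethyl)-2,3-dimethyl-2-(prop-2-en-1-yl)cyclopentan-1-ol | C=CC[C@@]1(C)[C@@H](C)CC[C@]1(O)C(C)(Br)Br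
F2 | step 6 | lithium (3S,4S)-2,3,4-trimethyl-3-(prop-2-en-1-yl)cyclohex-1-en-1-olate | C=CC[C@@]1(C)[C@@H](C)CCC(O[Li])=C1C
F3 | step 6 | trimethyl{[(3S,4S)-2,3,4-trimethyl-3-(prop-2-en-1-yl)cyclohex-1-en-1-yl]oxy}silane | C=CC[C@@]1(C)[C@@H](C)CCC(O[Si](C)(C)C)=C1C
F4 | step 2 | (2R,3R)-2,3-dimethyl-2-(prop-2-en-1-yl)cyclopentan-1-one | C=CC[C@]1(C)[C@H](C)CCC1=O
F5 | step 2 | (1S,2R,3R)-1-(1-ethoxyethenyl)-2,3-dimethyl-2-(prop-2-en-1-yl)cyclopentan-1-ol | C=CC[C@]1(C)[C@H](C)CC[C@@]1(O)C(=C)OCC
F6 | step 2 | 1-[(1S,2R,3R)-1-hydroxy-2,3-dimethyl-2-(prop-2-en-1-yl)cyclopentyl]ethan-1-one | C=CC[C@]1(C)[C@H](C)CC[C@@]1(O)C(C)=O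
F7 | step 2 | (1S,2R,3R)-1-[(1R)-1-hydroxyethyl]-2,3-dimethyl-2-(prop-2-en-1-yl)cyclopentan-1-ol | C=CC[C@]1(C)[C@H](C)CC[C@@]1(O)[C@@H](C)O
F8 | step 12 | (2R,3S,4S)-3-[(2R,3E)-5-[3-chloro-2,6-bis(methoxymethoxy)-4-methylphenyl]-2-hydroxy-3-methylpent-3-en-1-yl]-2,3,4-trimethylcyclohexan-1-one | Cc1cc(OCOC)c(C/C=C(\C)[C@H](O)C[C@@]2(C)[C@@H](C)CCC(=O)[C@@H]2C)c(OCOC)c1Cl
F9 | step 12 | (2S,3E)-5-[3-chloro-2,6-bis(methoxymethoxy)-4-methylphenyl]-3-methyl-1-[(1S,2R,6S)-1,2,6-trimethyl-3-oxocyclohexyl]pent-3-en-2-yl 4-nitrobenzoate | Cc1cc(OCOC)c(C/C=C(\C)[C@@H](OC(=O)c3ccc(cc3)[N+](=O)[O-])C[C@@]2(C)[C@@H](C)CCC(=O)[C@@H]2C)c(OCOC)c1Cl
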